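The easy step, first end groups + second end groups to links, is quick: green already shows 70.4% links at 1.00 min. Links are then lost to first end groups, giving side product, and to second end groups, giving over-reaction product.

common to all: first end groups 0.037 M

| flask | second end groups | remark | time |
|---|---|---|---|
| amber | 0.72 equiv | run made earlier |  |
| green | 1.1 equiv | run made earlier |  |
| autumn | 1.50 equiv |  | 20 min |
| dawn | 0.980 equiv |  | 20 min |

| run | time / min | links / % | side product / % |
|---|---|---|---|
| amber | 2.50 | 46.6 | 40.3 |
| amber | 5.00 | 40.9 | 50.7 |
| amber | 8.00 | 37.2 | 57.2 |
| amber | 10.0 | 36.7 | 59.8 |
| amber | 12.0 | 34.3 | 60.3 |
| amber | 15.0 | 36.4 | 62.6 |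
| green | 1.00 | 70.4 | 16.7 |
| green | 2.00 | 68.7 | 17.7 |
| green | 3.00 | 65.1 | 20.0 |
| green | 5.00 | 61.5 | 19.6 |
| green | 8.00 | 59.6 | 19.2 |
| green | 15.0 | 59.9 | 20.7 |

(each reading ± 1 percentage point)

- the flask that ends with the higher share of links in all that became links or side product or over-reaction product, or "neither" when 2 percentage points or less lies between them (autumn / dawn / neither)
- share of links in all that became links or side product or over-reaction product, autumn
- share of links in all that became links or side product or over-reaction product, dawn

- in percentages every species weighs as the first end groups in it: one side product counts as two
- candidate steps: first end groups + links -> side product; first end groups + second end groups -> links; second end groups + links -> over-reaction product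

A link holds one of each end group, a side product two first and one second, an over-reaction product one first and two second. Once free end groups are gone, twice the first charge less the second charge drops over-reaction product from the count: links plus 1.50 times side product equal two minus the equivalents. That sum is the link budget (a stoichiometric balance), 50.0% for autumn and 102% for dawn. Two amounts matter, then: the budget and the cost of side product. Green, with links flat at 59.6% and 59.9%, gives 58.9% from its budget and side product.

Side product reads 62.6% in amber and 20.7% in green. A straight line between them, a reckoning made here, puts dawn near 33.9% side product, so links near 51.1%, while autumn stands below its budget by the cost of its side product. Dawn is the pick.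

The forecast also says dawn, with 32% for autumn and a higher 61% for dawn, since in autumn “the excess second end groups consume links down to about 32%”. Its dawn figure stands above the 51.1% of the straight line reckoned here.

    first end groups + links → side product (k = 0.307 M⁻¹ s⁻¹)
    first end groups + second end groups → links (k = 3.21 M⁻¹ s⁻¹)
    second end groups + links → over-reaction product (k = 0.195 M⁻¹ s⁻¹)

Autumn gives 35.5% and dawn 59.8%, so dawn ends higher. At 20.0 min autumn holds 54.1% as over-reaction product against 10.4% as side product. Dawn's budget less the cost of its 28.1% side product gives 59.9%. Autumn's budget less the cost of 10.4% gives 34.4%, and at 200 min, with second end groups at 0%, autumn holds 34.4% links.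

(The numbers in the tables were generated by integration with constants of no real substance.)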